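**Plan**
- Ring atoms are numbered as in the target: C1 bears OH, C2, C3 and C6 bear Br, C4 bears CH2OH, C5 bears H.
- Retrosynthesis: the phenol is masked as a methoxymethyl ether and the CH2–OH bond is traced back to a CH2–Si bond. The neighbouring C4–CH2 and C3–Br bonds are then cut together to expose a C3≡C4 aryne, and the C2 and C6 bromines go back to phenol-directed bromination.
- Enabling feature: C3–Br and C4–CH2OH sit on adjacent ring carbons. The bromine on C2, beside C3, polarises the C3≡C4 aryne so that carbon enters at C4 and the metal (later bromine) ends at C3.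
- Forward: hydroquinone monobenzoate is dibrominated, protected, debenzoylated and triflated. C–H magnesiation with loss of triflate gives the aryne, a silylmethyl Grignard reagent adds, and a bromine donor caps C3. Tamao oxidation and acetal hydrolysis finish the chain.
- No ring is formed at any stage; the target is achiral, so no stereochemistry has to be set.

Key step: step 6

Remark: Grignard reagent 7 is used as a titrated THF solution. SMILES carry no stereodescriptors because no compound has a stereocentre.

**Step 1**
Reactants: 1 4-hydroxyphenyl benzoate
Product: 2 3,5-dibromo-4-hydroxyphenyl benzoate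
Conditions: Br2 (2.1 equiv), AcOH, rt
Reagents that add atoms: bromine, BrBr
Why: Electrophilic aromatic bromination; the free hydroxyl activates only its two ortho positions (para is blocked and the benzoyloxy group is a much weaker donor), so two equivalents of bromine should stop at the 3,5-dibromide.

**Step 2**
Reactants: 2 3,5-dibromo-4-hydroxyphenyl benzoate
Product: 3 3,5-dibromo-4-(methoxymethoxy)phenyl benzoate
Conditions: MOMCl, iPr2NEt, CH2Cl2, 0 °C → rt
Reagents that add atoms: chloromethyl methyl ether, COCCl
Why: O-Alkylation of a phenol (methoxymethyl acetal formation); the acidic 2,6-dibromophenol is readily deprotonated by the amine and the small, reactive chloromethyl ether tolerates the two flanking bromines, while the aryl benzoate is inert to these conditions.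

**Step 3**
Reactants: 3 3,5-dibromo-4-(methoxymethoxy)phenyl benzoate
Product: 4 3,5-dibromo-4-(methoxymethoxy)phenol
Conditions: K2CO3, MeOH, rt; aq. NH4Cl work-up
Reagents that add atoms: none
Why: Base-mediated transesterification (methanolysis) of an aryl ester; the phenoxide leaving group makes the benzoate labile, whereas the acetal and the aryl bromides are stable to carbonate in methanol.

**Step 4**
Reactants: 4 3,5-dibromo-4-(methoxymethoxy)phenol
Product: 5 3,5-dibromo-4-(methoxymethoxy)phenyl trifluoromethanesulfonate
Conditions: Tf2O, pyridine, CH2Cl2, −78 → 0 °C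
Reagents that add atoms: trifluoromethanesulfonic anhydride, O=S(=O)(OS(=O)(=O)C(F)(F)F)C(F)(F)F
Why: O-Sulfonylation of an unhindered phenol with triflic anhydride, the standard aryl triflate synthesis; the pyridine-buffered, cold medium should spare the methoxymethyl acetal.

**Step 5**
Reactants: 6 (chloromethyl)(isopropoxy)dimethylsilane
Product: 7 {[isopropoxy(dimethyl)silyl]methyl}magnesium chloride
Conditions: Mg turnings, BrCH2CH2Br (cat.), THF, reflux, then rt
Reagents that add atoms: magnesium, [Mg]
Why: Grignard formation by insertion of magnesium into the primary C–Cl bond; this α-silyl Grignard reagent is an established hydroxymethyl anion equivalent, and the hindered isopropoxy group on silicon resists attack by the reagent itself.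

**Step 6**
Reactants: 5 3,5-dibromo-4-(methoxymethoxy)phenyl trifluoromethanesulfonate; 7 {[isopropoxy(dimethyl)silyl]methyl}magnesium chloride; 8 1,2-dibromo-1,1,2,2-tetrachloroethane
Product: 12 isopropoxydimethyl[2,3,5-tribromo-4-(methoxymethoxy)benzyl]silane, via magnesiated triflate 9 (not isolated), via bromoaryne 10 (not isolated), via arylmagnesium chloride 11 (not isolated)
Conditions: 5 + 7 (3 equiv), THF, −40 °C; TMPMgCl·LiCl (1.2 equiv), −40 → −25 °C; then 8 (5 equiv), −40 → 0 °C
Reagents that add atoms: none
Why: TMPMgCl·LiCl should remove the ring hydrogen at C3 of 5 (C3–H and C5–H are equivalent by symmetry, each acidified by a flanking triflate and bromine), and the arylmagnesium 9 then expels triflate, a far better leaving group than the bromide on its other side, so only the C3≡C4 aryne 10 arises. The closest known reactions are aryne generation from 2-magnesiated aryl sulfonates and the Hart-type addition of Grignard reagents to 3-haloarynes with electrophilic capture of the new arylmagnesium; here they are combined as one three-component aryne carbomagnesiation–bromination. The bromine on C2 distorts the aryne and stabilises negative charge on C3, and C4 is also the less hindered terminus because its other neighbour C5 bears only hydrogen, so the carbon of 7 should enter at C4 and magnesium should end at C3 in 11. Bromine transfer from 8 to 11, with loss of tetrachloroethene, then forms the C3–Br bond. No ring is closed and no stereocentre is created; the selectivities needed are the leaving-group choice (triflate over bromide) and the C4/C3 orientation of addition, both secured by the substituents just named. Because 11 carries an ortho bromide it could itself collapse to a second aryne, so addition and quench are kept at or below −25 °C, where 2-bromoarylmagnesium halides persist.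

**Step 7**
Reactants: 12 isopropoxydimethyl[2,3,5-tribromo-4-(methoxymethoxy)benzyl]silane
Product: 13 [2,3,5-tribromo-4-(methoxymethoxy)phenyl]methanol
Conditions: 30% aq. H2O2, KF, KHCO3, THF/MeOH (1:1), rt
Reagents that add atoms: hydrogen peroxide, OO
Why: Tamao–Fleming oxidation; the fluoride-activated alkoxysilane is attacked by hydroperoxide and the benzylic carbon migrates from silicon to oxygen, while aryl bromides and the acetal are inert to bicarbonate-buffered peroxide.

**Step 8**
Reactants: 13 [2,3,5-tribromo-4-(methoxymethoxy)phenyl]methanol
Product: 14 2,3,6-tribromo-4-(hydroxymethyl)phenol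
Conditions: 2 M aq. HCl, THF, 40 °C
Reagents that add atoms: none
Why: Acid-catalysed acetal hydrolysis of the methoxymethyl ether; with water as the only bulk nucleophile any transient benzylic ionisation of the para-hydroxybenzyl alcohol simply returns the alcohol, and the three bromines disfavour that ionisation.

**Compound list**
1 | 4-hydroxyphenyl benzoate | O=C(Oc1ccc(O)cc1)c1ccccc1 | starting material
2 | 3,5-dibromo-4-hydroxyphenyl benzoate | O=C(Oc1cc(Br)c(O)c(Br)c1)c1ccccc1 | intermediate
3 | 3,5-dibromo-4-(methoxymethoxy)phenyl benzoate | COCOc1c(Br)cc(OC(=O)c2ccccc2)cc1Br | intermediate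
4 | 3,5-dibromo-4-(methoxymethoxy)phenol | COCOc1c(Br)cc(O)cc1Br | intermediate
5 | 3,5-dibromo-4-(methoxymethoxy)phenyl trifluoromethanesulfonate | COCOc1c(Br)cc(OS(=O)(=O)C(F)(F)F)cc1Br | intermediate
6 | (chloromethyl)(isopropoxy)dimethylsilane | CC(C)O[Si](C)(C)CCl | starting material
7 | {[isopropoxy(dimethyl)silyl]methyl}magnesium chloride | CC(C)O[Si](C)(C)C[Mg]Cl | intermediate
8 | 1,2-dibromo-1,1,2,2-tetrachloroethane | BrC(Cl)(Cl)C(Cl)(Cl)Br | starting material
9 | [2,4-dibromo-3-(methoxymethoxy)-6-(trifluoromethylsulfonyloxy)phenyl]magnesium chloride (magnesiated triflate) | COCOc1c(Br)cc(OS(=O)(=O)C(F)(F)F)c([Mg]Cl)c1Br | intermediate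
10 | 3,5-dibromo-4-(methoxymethoxy)-1,2-didehydrobenzene (bromoaryne) | COCOC1=C(Br)C#CC=C1Br | intermediate
11 | [2,4-dibromo-6-{[isopropoxy(dimethyl)silyl]methyl}-3-(methoxymethoxy)phenyl]magnesium chloride (arylmagnesium chloride) | COCOc1c(Br)cc(C[Si](C)(C)OC(C)C)c([Mg]Cl)c1Br | intermediate
12 | isopropoxydimethyl[2,3,5-tribromo-4-(methoxymethoxy)benzyl]silane | COCOc1c(Br)cc(C[Si](C)(C)OC(C)C)c(Br)c1Br | intermediate
13 | [2,3,5-tribromo-4-(methoxymethoxy)phenyl]methanol | COCOc1c(Br)cc(CO)c(Br)c1Br | intermediate
14 | 2,3,6-tribromo-4-(hydroxymethyl)phenol | OCc1cc(Br)c(O)c(Br)c1Br | target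

**Step count**
Total step count: 8.
Longest linear sequence: 7 steps (steps 1–4 and 6–8); step 5 prepares the Grignard reagent on a side branch.

**Steps most likely to fail**

Step 6. Several processes could spoil the key step:
- the hindered amide may metalate C3–H too slowly at the temperature the adduct tolerates;
- the weakly nucleophilic α-silyl Grignard reagent may lose the race for the aryne to the amide, or attack the triflate at sulfur;
- the magnesiated triflate may undergo sulfonyl migration instead of elimination;
- the adduct may expel its ortho bromide before the quench.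

Fallback: generate the same aryne without any amide base, by iodine–magnesium exchange on an ortho-iodoaryl arenesulfonate. Setting out from phenol 4, mono-iodination ortho to the hydroxyl (N-iodosuccinimide, MeCN, 0 °C) should give 3,5-dibromo-2-iodo-4-(methoxymethoxy)phenol F1. Sulfonylation (4-ClC6H4SO2Cl, Et3N, CH2Cl2) should give 3,5-dibromo-2-iodo-4-(methoxymethoxy)phenyl 4-chlorobenzenesulfonate F2. Treatment with iPrMgCl (1.0 equiv, THF, −78 °C) should exchange only the iodine and give [2,4-dibromo-6-{[(4-chlorophenyl)sulfonyl]oxy}-3-(methoxymethoxy)phenyl]magnesium chloride F3, which is not isolated and should persist at that temperature. Reagent 7 is then added and the mixture warmed just until the sulfonate is lost, so that 7 is the only nucleophile present when aryne 10 forms. Carbomagnesiation to 11 and quench with 8 bring the sequence back to the route at 12.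

Step 7. Fluoride-triggered protodesilylation of the benzylic C–Si bond may outrun oxygen insertion, because the electron-poor tribromoarene stabilises the benzylic carbanion. Fallback: make that cleavage the intended reaction and install oxygen by benzylic halogenation. Setting out from 12, CsF in wet DMF should give 2,3,5-tribromo-4-(methoxymethoxy)toluene F4. Wohl–Ziegler bromination (N-bromosuccinimide, AIBN, PhCF3, 80 °C) should give 2,3,5-tribromo-4-(methoxymethoxy)benzyl bromide F5. Hydrolysis (CaCO3, H2O/1,4-dioxane, reflux) comes back to the route at 13.

Step 8. Acid may ionise the benzylic C–O bond once the para-hydroxyl is freed (quinone-methide-type solvolysis), leading to etherification by the released methanol or to self-condensation. Fallback: carry the benzylic carbon through the acid step at the aldehyde oxidation level, where it cannot ionise. Setting out from 13, oxidation with MnO2 (CH2Cl2, rt) should give 2,3,5-tribromo-4-(methoxymethoxy)benzaldehyde F6. Acetal hydrolysis (2 M aq. HCl, THF, 40 °C) should give 2,3,5-tribromo-4-hydroxybenzaldehyde F7. Reduction with NaBH4 (THF/H2O, 0 °C; aq. NH4Cl work-up) comes back to the route at target 14.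

**Further compounds**
F1 | step 6 | 3,5-dibromo-2-iodo-4-(methoxymethoxy)phenol | COCOc1c(Br)cc(O)c(I)c1Br
F2 | step 6 | 3,5-dibromo-2-iodo-4-(methoxymethoxy)phenyl 4-chlorobenzenesulfonate | COCOc1c(Br)cc(OS(=O)(=O)c2ccc(Cl)cc2)c(I)c1Br
F3 | step 6 | [2,4-dibromo-6-{[(4-chlorophenyl)sulfonyl]oxy}-3-(methoxymethoxy)phenyl]magnesium chloride | COCOc1c(Br)cc(OS(=O)(=O)c2ccc(Cl)cc2)c([Mg]Cl)c1Br
F4 | step 7 | 2,3,5-tribromo-4-(methoxymethoxy)toluene | COCOc1c(Br)cc(C)c(Br)c1Br
F5 | step 7 | 2,3,5-tribromo-4-(methoxymethoxy)benzyl bromide | COCOc1c(Br)cc(CBr)c(Br)c1Br
F6 | step 8 | 2,3,5-tribromo-4-(methoxymethoxy)benzaldehyde | COCOc1c(Br)cc(C=O)c(Br)c1Br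
F7 | step 8 | 2,3,5-tribromo-4-hydroxybenzaldehyde | O=Cc1cc(Br)c(O)c(Br)c1Br
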